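**Strategy.** Numbering: O1, C2 (heptyl), C3, C4 (ketone), C4a, C5, C6 (decyl), O7, C8 (lactone carbonyl), C8a; ring A is the lactone, ring B the pyranone. The route rests on cutting the C4–C4a bond of ring B. Both ends of that bond are acceptor carbons in the target: C4 is a ketone carbon and C4a sits β to C8 across C8a=C4a, while O1 on C8a is the only other link between the rings. A nickel/chromium reductive coupling turns a C4a–I bond into an alkenylchromium that adds to a C4 aldehyde, forming C4–C4a and closing ring B in one operation. The precursor is the ring-A iodo enol-ether lactone (iodine on C4a) whose O1 carries an (S)-3-oxydecanal chain.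

Key step: step 8

Remark: the ring closure is expected to give both C4 epimers of 17; they are carried on together because step 9 turns C4 into the ketone carbon, and the SMILES of 16 and 17 show the 2,4-cis (4R) epimer.

**Route**

Step 1
Reactants: 1 ethyl pyruvate
Product: 2 ethyl (E)-2-(2,2-dimethylhydrazinylidene)propanoate
Conditions: Me2NNH2 (1.1 equiv), AcOH (cat.), MgSO4, CH2Cl2, rt
Reagents that add atoms: 1,1-dimethylhydrazine, CN(C)N
Why: Acid-catalysed condensation of the ketone with the NH2 group gives the N,N-dimethylhydrazone (hydrazone formation), which masks the ketone and leaves the methyl group as the only site for deprotonation in step 2; the C=N geometry has no consequence later.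

Step 2
Reactants: 2 ethyl (E)-2-(2,2-dimethylhydrazinylidene)propanoate; 3 (R)-1,2-epoxydodecane
Product: 6 (R)-6-decyl-3-(2,2-dimethylhydrazinylidene)tetrahydro-2H-pyran-2-one, via lithium azaenolate 4 (not isolated), via lithium alkoxide 5 (not isolated)
Conditions: LDA (1.05 equiv), THF, −78 °C (2 added to the base); 3, −78 °C → rt; AcOH; then CSA (cat.), PhMe, rt
Reagents that add atoms: none
Why: Hydrazone azaenolate alkylation (Corey–Enders type): LDA removes a methyl proton of 2, the carbon terminus of azaenolate 4 opens the epoxide at its unsubstituted carbon by SN2 so the (R) carbinol centre (the later C6) is untouched, and alkoxide 5 closes the six-membered lactone on the ester, with acid completing the lactonisation.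

Step 3
Reactants: 6 (R)-6-decyl-3-(2,2-dimethylhydrazinylidene)tetrahydro-2H-pyran-2-one
Product: 7 (R)-6-decyl-3-hydroxy-5,6-dihydro-2H-pyran-2-one
Conditions: 1 M aq HCl, THF, rt; PhMe azeotrope
Reagents that add atoms: water, O
Why: Aqueous-acid hydrolysis of the hydrazone (through its ene-hydrazine tautomer) should free the α-keto lactone, which rests as the conjugated, hydrogen-bonded enol; C6 is not involved.

Step 4
Reactants: 7 (R)-6-decyl-3-hydroxy-5,6-dihydro-2H-pyran-2-one
Product: 8 (R)-6-decyl-3-hydroxy-4-iodo-5,6-dihydro-2H-pyran-2-one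
Conditions: NIS (1.05 equiv), CH2Cl2, 0 °C, dark
Reagents that add atoms: N-iodosuccinimide, O=C1CCC(=O)N1I
Why: Electrophilic α-halogenation of a 1,2-dicarbonyl enol: iodonium is taken up at the nucleophilic β-carbon of the enol (C4 of the lactone, the later C4a) and re-enolisation should give the stable iodo enol, as in the halogenation of cyclic 1,2-diones.

Step 5
Reactants: 9 octanal
Product: 11 (R)-undec-1-en-4-ol, via borinate ester 10 (not isolated)
Conditions: (−)-Ipc2B(allyl) (1 M in pentane, 1.2 equiv), Et2O, −78 °C; then 3 M NaOH, 30% H2O2, 0 °C → rt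
Reagents that add atoms: (−)-B-allyldiisopinocampheylborane, C=CCB([C@@H]1C[C@@H]2C[C@H]([C@H]1C)C2(C)C)[C@@H]1C[C@@H]2C[C@H]([C@H]1C)C2(C)C
Why: Brown allylboration through a chair-like six-membered transition state in which the isopinocampheyl groups of the (+)-α-pinene-derived reagent direct allyl transfer to the Si face of octanal, which sets the (R) carbinol centre; oxidative work-up frees the alcohol.

Step 6
Reactants: 8 (R)-6-decyl-3-hydroxy-4-iodo-5,6-dihydro-2H-pyran-2-one; 11 (R)-undec-1-en-4-ol
Product: 12 (R)-6-decyl-4-iodo-3-{[(S)-undec-1-en-4-yl]oxy}-5,6-dihydro-2H-pyran-2-one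
Conditions: PPh3, DIAD, THF, 0 °C (betaine preformed); then 11 and 8, 0 °C → rt
Reagents that add atoms: none
Why: Mitsunobu etherification: the acidic enol OH of 8 protonates the betaine and its oxygen displaces the oxyphosphonium of 11 by SN2 with inversion, turning the (R) carbinol into the (S) ether carbon (the later C2), while iodine on the neighbouring carbon blocks C-alkylation.

Step 7
Reactants: 12 (R)-6-decyl-4-iodo-3-{[(S)-undec-1-en-4-yl]oxy}-5,6-dihydro-2H-pyran-2-one
Product: 14 (S)-3-{[(R)-6-decyl-4-iodo-2-oxo-5,6-dihydro-2H-pyran-3-yl]oxy}decanal, via vicinal diol 13 (not isolated)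
Conditions: OsO4 (2 mol%), NaIO4 (4 equiv), 2,6-lutidine (2 equiv), dioxane/H2O 3:1, rt; crude 14 used at once
Reagents that add atoms: osmium tetroxide, O=[Os](=O)(=O)=O (oxygen donor, turned over by sodium periodate, [Na+].[O-]I(=O)(=O)=O)
Why: Lemieux–Johnson oxidation: osmium tetroxide should dihydroxylate the monosubstituted terminal alkene much faster than the tetrasubstituted ring alkene deactivated by the lactone carbonyl and iodine, periodate cleaves diol 13, and the lutidine buffer keeps the β-oxy aldehyde from eliminating, as it does for β-acyloxy aldehydes made in the same way.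

Step 8
Reactants: 14 (S)-3-{[(R)-6-decyl-4-iodo-2-oxo-5,6-dihydro-2H-pyran-3-yl]oxy}decanal
Product: 17 (2S,4R,6R)-6-decyl-2-heptyl-4-hydroxy-3,4,5,6-tetrahydro-2H-pyrano[2,3-c]pyran-8-one, via alkenylchromium species 15 (not isolated), via chromium alkoxide 16 (not isolated)
Conditions: CrCl2 (6 equiv), NiCl2 (5 mol%), degassed DMF/THF, rt, 0.005 M, slow addition of 14; aq NH4Cl
Reagents that add atoms: none
Why: Ni(0), formed from NiCl2 by Cr(II), inserts into the C4a–I bond of the β-iodo enoate and passes the alkenyl group to Cr(III); the resulting alkenylchromium, now nucleophilic at C4a, adds to the tethered C4 aldehyde (intramolecular Nozaki–Hiyama–Kishi coupling, the closest precedent being NHK cyclisations of β-iodo enoates onto aldehydes). Ring B (O1, C2, C3, C4, C4a, C8a) closes in a 6-exo-trig mode, the C=O being exocyclic to the new ring. The new C4 carbinol centre is set only by substrate bias (heptyl at C2 pseudo-equatorial in a chair-like transition state), so an epimer mixture is expected and is acceptable because step 9 removes this centre. The step needs the aldehyde to react in preference to the lactone carbonyl C8 and needs the β-oxy aldehyde not to lose the enol-ether oxygen by elimination; the weakly basic, aldehyde-selective organochromium should secure both. High dilution favours ring closure over intermolecular coupling, and the C4 chromium alkoxide cannot attack C8 because that would place the C4a=C8a alkene at a bridgehead.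

Step 9
Reactants: 17 (2S,4R,6R)-6-decyl-2-heptyl-4-hydroxy-3,4,5,6-tetrahydro-2H-pyrano[2,3-c]pyran-8-one
Product: 18 (2S,6R)-6-decyl-2-heptyl-2,3,5,6-tetrahydropyrano[2,3-c]pyran-4,8-dione
Conditions: Dess–Martin periodinane (1.5 equiv), CH2Cl2, 0 °C → rt; Na2S2O3/NaHCO3 wash
Reagents that add atoms: none
Why: Dess–Martin oxidation of the secondary allylic alcohol should convert both C4 epimers into the one ketone under non-basic conditions, so C2 (β to the new ketone) and C6 are not exposed to retro-oxa-Michael or elimination pathways.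

**Compound list**

1 | ethyl pyruvate | CCOC(=O)C(C)=O | starting material
2 | ethyl (E)-2-(2,2-dimethylhydrazinylidene)propanoate | CCOC(=O)/C(C)=N/N(C)C | intermediate
3 | (R)-1,2-epoxydodecane | CCCCCCCCCC[C@@H]1CO1 | starting material
4 | lithium azaenolate of 2 | [Li+].CCOC(=O)C(=C)[N-]N(C)C | intermediate
5 | lithium alkoxide of ethyl (R)-2-(2,2-dimethylhydrazinylidene)-5-hydroxypentadecanoate | [Li+].CCCCCCCCCC[C@@H]([O-])CCC(=NN(C)C)C(=O)OCC | intermediate
6 | (R)-6-decyl-3-(2,2-dimethylhydrazinylidene)tetrahydro-2H-pyran-2-one | CCCCCCCCCC[C@@H]1CCC(=NN(C)C)C(=O)O1 | intermediate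
7 | (R)-6-decyl-3-hydroxy-5,6-dihydro-2H-pyran-2-one (enol of the 2,3-dione) | CCCCCCCCCC[C@@H]1CC=C(O)C(=O)O1 | intermediate
8 | (R)-6-decyl-3-hydroxy-4-iodo-5,6-dihydro-2H-pyran-2-one | CCCCCCCCCC[C@@H]1CC(I)=C(O)C(=O)O1 | intermediate
9 | octanal | CCCCCCCC=O | starting material
10 | (R)-undec-1-en-4-yl diisopinocampheylborinate | CCCCCCC[C@H](CC=C)OB([C@@H]1C[C@@H]2C[C@H]([C@H]1C)C2(C)C)[C@@H]1C[C@@H]2C[C@H]([C@H]1C)C2(C)C | intermediate
11 | (R)-undec-1-en-4-ol | CCCCCCC[C@@H](O)CC=C | intermediate
12 | (R)-6-decyl-4-iodo-3-{[(S)-undec-1-en-4-yl]oxy}-5,6-dihydro-2H-pyran-2-one | CCCCCCCCCC[C@@H]1CC(I)=C(O[C@@H](CCCCCCC)CC=C)C(=O)O1 | intermediate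
13 | (R)-6-decyl-3-{[(4S)-1,2-dihydroxyundecan-4-yl]oxy}-4-iodo-5,6-dihydro-2H-pyran-2-one (both carbinol epimers) | CCCCCCCCCC[C@@H]1CC(I)=C(O[C@@H](CCCCCCC)CC(O)CO)C(=O)O1 | intermediate
14 | (S)-3-{[(R)-6-decyl-4-iodo-2-oxo-5,6-dihydro-2H-pyran-3-yl]oxy}decanal | CCCCCCCCCC[C@@H]1CC(I)=C(O[C@@H](CCCCCCC)CC=O)C(=O)O1 | intermediate
15 | dichloro{(R)-6-decyl-2-oxo-3-{[(S)-1-oxodecan-3-yl]oxy}-5,6-dihydro-2H-pyran-4-yl}chromium(III), solvent ligands omitted | CCCCCCCCCC[C@@H]1CC([Cr](Cl)Cl)=C(O[C@@H](CCCCCCC)CC=O)C(=O)O1 | intermediate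
16 | dichlorochromium(III) alkoxide of 17 | CCCCCCCCCC[C@@H]1CC2=C(O[C@@H](CCCCCCC)C[C@H]2O[Cr](Cl)Cl)C(=O)O1 | intermediate
17 | (2S,4R,6R)-6-decyl-2-heptyl-4-hydroxy-3,4,5,6-tetrahydro-2H-pyrano[2,3-c]pyran-8-one (4S epimer carried along) | CCCCCCCCCC[C@@H]1CC2=C(O[C@@H](CCCCCCC)C[C@H]2O)C(=O)O1 | intermediate
18 | (2S,6R)-6-decyl-2-heptyl-2,3,5,6-tetrahydropyrano[2,3-c]pyran-4,8-dione | CCCCCCCCCC[C@@H]1CC2=C(O[C@@H](CCCCCCC)CC2=O)C(=O)O1 | target

**Step count and risk**

Total step count: 9. Longest linear sequence: 8 (steps 1, 2, 3, 4, 6, 7, 8, 9); step 5 is the side branch.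

Steps most likely to fail:

1. Step 8. The alkenylchromium may be protonated before it cyclises (loss of iodine without ring closure), the aldehyde may expel the enol-ether oxygen by β-elimination on the Lewis-acidic metal salts, or intermolecular coupling may outrun closure. Fallback: set out from 12 and come back at 18. The same C4–C4a bond is made by carbopalladation instead of carbonyl addition: an intramolecular Heck reaction of the C4a–I bond onto the terminal alkene (Pd(OAc)2, PPh3, Ag2CO3, MeCN, 70 °C) should close ring B 6-exo-trig and, after β-hydride elimination, give the exocyclic diene (2S,6R)-6-decyl-2-heptyl-4-methylidene-3,4,5,6-tetrahydro-2H-pyrano[2,3-c]pyran-8-one F1. Lemieux–Johnson cleavage of its methylidene group, the distal and more electron-rich alkene of the dienoate, should then give 18 directly, replacing steps 7–9.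

2. Step 6. Displacement at the hindered enol oxygen may be slow enough that the activated alcohol eliminates to a diene, and free phosphine may strip iodine from the minor α-iodo ketone tautomer of 8. Fallback: set out from 11 and come back at 12 by a phosphine-free Williamson etherification. Mesylation of 11 (MsCl, Et3N, CH2Cl2, 0 °C) gives (R)-undec-1-en-4-yl methanesulfonate F2, which the caesium enolate of 8 (Cs2CO3, DMF, 40 °C) should displace at oxygen with the same inversion.

3. Step 2. The azaenolate may condense with the ester of hydrazone that is not yet metalated, the epoxide opening may be sluggish, or lactonisation may stall at the open hydroxy ester. Fallback: set out from 3 and come back at 7, replacing steps 1–3 with enolate chemistry of a saturated lactone. BF3·OEt2-promoted opening of 3 by lithiated ethyl propiolate (THF, −78 °C) gives ethyl (R)-5-hydroxypentadec-2-ynoate F3. Hydrogenation (H2, Pd/C, EtOAc) followed by TsOH (cat.) in PhMe gives (R)-6-decyltetrahydro-2H-pyran-2-one F4. Enolate hydroxylation (LiHMDS, THF, −78 °C; Davis oxaziridine) gives (6R)-6-decyl-3-hydroxytetrahydro-2H-pyran-2-one F5 as a C3 epimer mixture, and Swern oxidation gives the keto lactone, which enolises to 7.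

**Further compounds**

F1 | step 8 | (2S,6R)-6-decyl-2-heptyl-4-methylidene-3,4,5,6-tetrahydro-2H-pyrano[2,3-c]pyran-8-one | CCCCCCCCCC[C@@H]1CC2=C(O[C@@H](CCCCCCC)CC2=C)C(=O)O1
F2 | step 6 | (R)-undec-1-en-4-yl methanesulfonate | CCCCCCC[C@@H](OS(C)(=O)=O)CC=C
F3 | step 2 | ethyl (R)-5-hydroxypentadec-2-ynoate | CCCCCCCCCC[C@@H](O)CC#CC(=O)OCC
F4 | step 2 | (R)-6-decyltetrahydro-2H-pyran-2-one | CCCCCCCCCC[C@@H]1CCCC(=O)O1
F5 | step 2 | (6R)-6-decyl-3-hydroxytetrahydro-2H-pyran-2-one (C3 epimers) | CCCCCCCCCC[C@@H]1CCC(O)C(=O)O1
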